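## The problem

Penicimutamide B (24) is a hexacycle: a 3H-indole is spiro-linked at C3, through oxygen, to a six-membered cyclic carbamate; the carbamate bridges a cyclohexane (together a 2-oxa-4-azabicyclo[3.3.1]nonan-3-one); and the cyclohexane is trans-fused to an indolizidine whose piperidine ring ends in a carbinolamine. The cyclohexane is crowded: C3, the indolenine C2, the CMe2 carbon and the aminated carbon are fully substituted, and the single CH of the ring lies between the last two. There are five stereocentres: C3 (S), the aminated carbon (S), the ring-fusion CH (R), the pyrrolidine CH (R) and the carbinolamine CH (R). The carbamate bridge ties C3 to the aminated carbon, so one fixes the other, and the ring-fusion hydrogen is axial and anti to the carbamate nitrogen. The last two centres sit in an all-chair piperidine (pyrrolidine carbon equatorial, hydroxyl axial and anti to the amine lone pair), so they can be left to equilibrate. Three groups are fragile: the carbinolamine (ionises, exchanges with alcohols), the C=N bond (reduced by hydride), and the tertiary C3–O bond (1,2-shifts as the free alcohol; possible ionisation as an ester once an ene-amine tautomer is available). The enabling feature is that the CMe2 carbon is α to the indolenine C=N and bonded to the ring-fusion CH, so as an isopropyl group it is a latent carbon nucleophile. The aminated carbon carries two carbon arms, the ring-fusion CH and the carbinolamine carbon, which can start as two identical nitrovinyl groups, so one Michael addition closes the cyclohexane and desymmetrises the aminated carbon under control of C3.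

## Retrosynthesis

**24 to 23.** A nitro group is added back on the ring CH2 between the ring-fusion and pyrrolidine carbons. No skeletal bond is cut, but the carbon becomes a carbon acid that can be joined to an imine. The alternative, alkylating a metalated pyrrolidine with a neopentyl-type electrophile, has little chance at this position. The forward reaction is a radical denitration that must leave the carbinolamine and the C=N bond alone.

**23 to 19 and 21.** The C–C bond from the nitro carbon to pyrrolidine C2 and the N–C(OH) bond are cut, giving γ-nitro aldehyde 19 and the cyclic imine 21 (made from pyrrolidine 20). Against a lactam-based endgame, this brings the carbinolamine carbon in at the aldehyde oxidation level, so no late partial reduction is needed. The piperidine ring is opened, the pyrrolidine ring leaves with the imine, and the pyrrolidine, nitro-bearing and carbinolamine stereocentres disappear. The forward nitro-Mannich addition and ring closure must be reversible, so that the all-chair isomer collects.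

**19 to 17.** The aldehyde is traced to a second nitrovinyl group (C=C cleavage in the forward direction). This is what allows both arms on the aminated carbon to be identical one step earlier. The forward reaction must cleave an electron-poor alkene in the presence of a nitroalkane and the 3H-indole.

**17 to 16 (key).** The CMe2–CH bond is cut. Of the six cyclohexane bonds, this is the one whose removal leaves a precursor with a single stereocentre (C3) and an achiral aminated carbon with two identical arms. Cutting at C3 or at the aminated carbon would leave the quaternary stereocentres to be made separately. The forward reaction must pick the arm cis to C2 and place the nitromethyl group equatorial.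

**16 to 13 and 14, then 12.** Both C=C bonds are cut by Henry logic to dialdehyde 13 and two equivalents of nitromethane 14, and 13 is traced to diol 12. Treating both arms in the same operations keeps the aminated carbon achiral. The forward double nitroaldol must not fragment the non-enolisable malondialdehyde.

**12 to 11, 10 and 9.** The carbamate C(=O)–O bond is cut back to a Boc group and a tertiary alcohol (10), and the C3–O bond back to the indole 9. Closing the carbamate from the Boc group already on nitrogen needs no external carbonyl source. The primary hydroxyls would win the race for the Boc carbonyl (five-membered oxazolidinone), so they are masked as an acetonide from 9 to 11. The forward hydroxylation is the only enantio-determining step.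

**9 to 8, 7, then 5 and 6.** The bond between the indolylmethyl carbon and the aminated carbon is cut, giving gramine 5 and aminomalonate 6. Malonate 7 delivers the quaternary aminated carbon with two equal arms in one step, and reduction to diol 8 precedes indole oxidation because hydride would attack a 3H-indole.

**5 to 4, 3, then 1 and 2.** The aminomethyl group is removed (Mannich), the indole opened to alkynylaniline 3, and 3 cut at the aryl–alkyne bond to 2-iodoaniline 1 and 3-methylbut-1-yne 2. This places the isopropyl group at C2 without regiochemical ambiguity.

## Roads not taken

Alternative 1: Dehydrotryptophan vinylindole Diels–Alder.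
- **Cut:** the indole C2–CMe2 bond and the bond from the aminated carbon to the ring-fusion CH, in a [4+2] sense, with the indole still aromatic and a lactam in place of the carbinolamine.
- **Forward step:** heating or acid activation of the Z-dehydrotryptophan amide A1, whose 3-vinylindole unit is the diene and whose tethered prenyl olefin is the dienophile, would give pentacyclic indole lactam A2 after a hydrogen shift.
- **Merits:** two rings, two C–C bonds and both cyclohexane stereocentres form in one step. The pyrrolidine stereocentre is bought rather than made, so no asymmetric catalyst is needed. The route is more convergent and probably shorter, and intramolecular cycloadditions of this kind are closer to known chemistry. In these respects it is better than the chosen plan.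
- **Weak points:** the dienophile is an unactivated trisubstituted olefin and the diene terminus is the fully substituted α-carbon of a dehydroamino acid, so two hindered centres must join without electronic matching. Forcing conditions invite Z/E isomerisation. Facial control rests on one remote centre relayed through an amide rotamer. A2 then needs C3 hydroxylation on the face syn to nitrogen (a substrate-controlled step of unknown sense on a rigid pentacycle) and partial reduction of a hindered lactam beside a carbamate.
- **Comparison:** the chosen plan installs the C3 oxygen first and uses it as the control element, and the carbinolamine carbon arrives as an aldehyde. It pays with a longer linear sequence and a key step without direct precedent.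

Alternative 2: Bridged intramolecular nitrone cycloaddition.
- **Cut:** the bond from the aminated carbon to the ring CH2 and the C3–O bond, with nitrogen and oxygen delivered together.
- **Forward step:** the N-benzyl nitrone A3 would add across its tethered α-(2-nitrophenyl) enone to give the bridged isoxazolidine A4 on a 2,2-dimethylcyclohexanone.
- **Merits:** the cis 1,3-N,O relationship that the carbamate needs is set in one step. Oxygen goes to the more substituted olefin carbon, which is the normal regiochemistry. The indolenine would form later by reliable nitro reduction and condensation onto the ketone. No asymmetric indole oxidation is required. On heteroatom delivery and indolenine formation it is at least as good as the chosen plan.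
- **Weak points:** the dipole is a ketonitrone next to a carbon bonded to CMe2, and it must react in the bridged mode to create two quaternary centres. Facial selectivity against the existing ring-fusion centre is open. A3 is an acyclic chain that already contains the ring-fusion CH in defined relation to the pyrrolidine centre, so the hindered CMe2–CH bond has to be made intermolecularly beforehand. The ester must later be brought to the aldehyde level beside a ketone or imine.
- **Comparison:** the chosen plan's precursor has one stereocentre and comes from an indole by standard steps, and the hindered bond is made intramolecularly.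

Alternative 3: Carbene-catalysed crossed benzoin.
- **Cut:** the C2–C3 bond of the cyclohexane, by acyl-anion logic.
- **Forward step:** an N-heterocyclic carbene would convert the CMe2 aldehyde of A5 into an acyl-anion equivalent that adds to the 2-nitrophenyl ketone, giving α-hydroxy ketone A6.
- **Merits:** intramolecular aldehyde–ketone benzoin closures to six-membered rings are well precedented. The step is catalytic and sets the C3 hydroxyl next to the CMe2 ketone. Its key step is better precedented than that of the chosen plan.
- **Weak points:** the aldehyde is α-quaternary, so carbene addition and acyl-anion formation are slow. The ketone is ortho-substituted. The new hydroxyl must end cis to the Boc-amino group or the carbamate cannot bridge, and the reversible reaction may settle on either epimer. The aminated quaternary carbon, the ring-fusion CH and the pyrrolidine centre must all be in place in A5, so the hard part moves into the precursor. The lactam reduction of Alternative 1 also returns.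
- **Comparison:** the chosen plan creates the aminated and ring-fusion centres in the key step itself, under control of C3.

Key step: step 12

Remarks on the chemistry (assumptions):
- 1-Pyrroline (21) is taken to be isolated and stored as its trimer and to react as the monomer that the trimer releases in solution.
- Which mirror-image form of the aspartyl peptide catalyst of step 7 gives the (S)-carbinol cannot be predicted for this substrate; the form that does is assumed to be found in a first run, both forms being equally accessible.

## Route

Step 1
Reactants: 1 2-iodoaniline; 2 3-methylbut-1-yne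
Product: 3 2-(3-methylbut-1-yn-1-yl)aniline
Conditions: PdCl2(PPh3)2 (2 mol %), CuI (4 mol %), Et3N, sealed tube, rt
Reagents that add atoms: none
Why: Sonogashira coupling (oxidative addition of the aryl iodide to zerovalent palladium, transmetalation from the copper acetylide, reductive elimination); free anilines are tolerated and the sealed vessel keeps the volatile alkyne in solution.

Step 2
Reactants: 3 2-(3-methylbut-1-yn-1-yl)aniline
Product: 4 2-(propan-2-yl)-1H-indole
Conditions: NaAuCl4·2H2O (4 mol %), EtOH, rt
Reagents that add atoms: none
Why: Gold-catalysed cycloisomerisation (5-endo-dig hydroamination) of a 2-alkynylaniline; the trivalent gold salt activates the alkyne for attack by the aniline nitrogen and protodeauration gives the 2-substituted indole.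

Step 3
Reactants: 4 2-(propan-2-yl)-1H-indole
Product: 5 N,N-dimethyl-1-[2-(propan-2-yl)-1H-indol-3-yl]methanamine (2-isopropylgramine)
Conditions: 37% aq. CH2O, 40% aq. Me2NH, AcOH, 0 °C → rt
Reagents that add atoms: formaldehyde, C=O; dimethylamine, CNC
Why: Mannich reaction; the iminium ion from formaldehyde and dimethylamine is attacked by the nucleophilic C3 of the 2-alkylindole.

Step 4
Reactants: 5 2-isopropylgramine; 6 diethyl 2-[(tert-butoxycarbonyl)amino]malonate
Product: 7 diethyl 2-[(tert-butoxycarbonyl)amino]-2-{[2-(propan-2-yl)-1H-indol-3-yl]methyl}malonate
Conditions: n-Bu3P (0.3 equiv), MeCN, reflux, N2 stream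
Reagents that add atoms: none
Why: Gramine alkylation of an aminomalonate (the classical tryptophan construction); phosphine-assisted loss of dimethylamine gives the 3-methylene-3H-indole, which the malonate carbanion captures, and the new quaternary carbon carries two identical esters and is not a stereocentre.

Step 5
Reactants: 7 diethyl 2-[(tert-butoxycarbonyl)amino]-2-{[2-(propan-2-yl)-1H-indol-3-yl]methyl}malonate
Product: 8 tert-butyl N-(1,3-dihydroxy-2-{[2-(propan-2-yl)-1H-indol-3-yl]methyl}propan-2-yl)carbamate
Conditions: LiBH4 (4 equiv), THF, 0 °C → rt; aqueous work-up
Reagents that add atoms: none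
Why: Borohydride reduction of both esters to the 2-amino-1,3-diol leaves the Boc group and the indole untouched; it is placed before indole oxidation because hydride would reduce a 3H-indole C=N bond.

Step 6
Reactants: 8 tert-butyl N-(1,3-dihydroxy-2-{[2-(propan-2-yl)-1H-indol-3-yl]methyl}propan-2-yl)carbamate
Product: 9 tert-butyl N-(2,2-dimethyl-5-{[2-(propan-2-yl)-1H-indol-3-yl]methyl}-1,3-dioxan-5-yl)carbamate
Conditions: Me2C(OMe)2, PPTS (10 mol %), acetone, rt
Reagents that add atoms: 2,2-dimethoxypropane, COC(C)(C)OC
Why: Acetonide formation on the 1,3-diol (the six-membered dioxane, as with other 2-(Boc-amino)-2-substituted propane-1,3-diols) masks the primary hydroxyls, which would otherwise capture the Boc carbonyl as an oxazolidinone in step 8.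

Step 7
Reactants: 9 tert-butyl N-(2,2-dimethyl-5-{[2-(propan-2-yl)-1H-indol-3-yl]methyl}-1,3-dioxan-5-yl)carbamate
Product: 10 tert-butyl N-(5-{[(3S)-3-hydroxy-2-(propan-2-yl)-3H-indol-3-yl]methyl}-2,2-dimethyl-1,3-dioxan-5-yl)carbamate
Conditions: Boc-Asp-Pro-type tetrapeptide catalyst (10 mol %), 30% aq. H2O2, DIC, DMAP (10 mol %), CHCl3, 0 °C
Reagents that add atoms: hydrogen peroxide, OO
Why: Peptide-catalysed enantioselective indole oxidation; the aspartic acid side chain is turned by DIC and H2O2 into a peracid that transfers oxygen to the C2=C3 bond, and the indole epoxide opens to the 3-hydroxy-3H-indole. The hydrogen-bonded peptide (the carbamate N–H is its handle) selects the face of C3, the only stereocentre formed because the dioxane carbon is achiral.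

Step 8
Reactants: 10 tert-butyl N-(5-{[(3S)-3-hydroxy-2-(propan-2-yl)-3H-indol-3-yl]methyl}-2,2-dimethyl-1,3-dioxan-5-yl)carbamate
Product: 11 dispiro carbamate in which C3 (S) of 2-(propan-2-yl)-3H-indole is C6 of a 1,3-oxazinan-2-one (bonded to the ring oxygen) and C4 of the oxazinanone is C5 of a 2,2-dimethyl-1,3-dioxane
Conditions: NaH (1.3 equiv), THF, 0 °C → rt
Reagents that add atoms: none
Why: Intramolecular transcarbamoylation; the tertiary alkoxide adds to the Boc carbonyl through a six-membered transition state and expels tert-butoxide, so the C3–O bond is not touched and the configuration is kept. Acylating the oxygen also blocks the 1,2-shifts of the free 3-hydroxy-3H-indole.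

Step 9
Reactants: 11 dispiro carbamate acetonide
Product: 12 (3S)-4',4'-bis(hydroxymethyl)-2-(propan-2-yl)spiro[indole-3,6'-[1,3]oxazinan]-2'-one
Conditions: 1 M aq. HCl, THF, rt; then NaHCO3
Reagents that add atoms: none
Why: Acid hydrolysis of the acetonide; the cyclic carbamate is stable to dilute acid and the protonated 3H-indole cannot form the ene-amine that would assist ionisation of the C3–O bond.

Step 10
Reactants: 12 (3S)-4',4'-bis(hydroxymethyl)-2-(propan-2-yl)spiro[indole-3,6'-[1,3]oxazinan]-2'-one
Product: 13 (3S)-2'-oxo-2-(propan-2-yl)spiro[indole-3,6'-[1,3]oxazinane]-4',4'-dicarbaldehyde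
Conditions: Dess–Martin periodinane (2.6 equiv), NaHCO3, CH2Cl2, 0 °C → rt
Reagents that add atoms: none
Why: Dess–Martin oxidation of both neopentyl primary alcohols under buffered conditions gives the non-enolisable dialdehyde, which is used at once without chromatography.

Step 11
Reactants: 13 (3S)-2'-oxo-2-(propan-2-yl)spiro[indole-3,6'-[1,3]oxazinane]-4',4'-dicarbaldehyde; 14 nitromethane
Product: 16 (3S)-4',4'-bis[(E)-2-nitroethenyl]-2-(propan-2-yl)spiro[indole-3,6'-[1,3]oxazinan]-2'-one, via bis-nitroaldol adduct 15 (not isolated)
Conditions: MeNO2 (excess), tetramethylguanidine (20 mol %), THF, 0 °C; then MsCl, Et3N, CH2Cl2, −20 → 0 °C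
Reagents that add atoms: nitromethane (the second equivalent, the same compound as 14), C[N+](=O)[O-]
Why: Twofold Henry (nitroaldol) addition, one molecule of nitromethane per aldehyde, then mesylation and E1cB elimination to the (E)-nitroalkenes; the carbinol diastereomers of 15 converge, and because both arms are treated alike the aminated carbon stays achiral.

Step 12
Reactants: 16 (3S)-4',4'-bis[(E)-2-nitroethenyl]-2-(propan-2-yl)spiro[indole-3,6'-[1,3]oxazinan]-2'-one
Product: 17 bridged tetracyclic carbamate: spiro carbon (S) joined through the carbamate and through C2–CMe2–CH to the aminated carbon (S), which keeps one (E)-2-nitroethenyl group; ring-fusion carbon (S) with an equatorial nitromethyl group and its hydrogen anti to the carbamate nitrogen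
Conditions: KN(SiMe3)2 (2.1 equiv), THF, −78 → −20 °C; AcOH, −78 °C
Reagents that add atoms: none
Why: Proposed new method: KN(SiMe3)2 removes the carbamate N–H and then, reversibly, the tertiary α-hydrogen of the 2-isopropyl-3H-indole, and the potassium aza-enolate (the metalated ene-amine tautomer) adds through its CMe2 carbon to the β-carbon of the nitrovinyl arm held over it, giving a nitronate that AcOH protonates; the closest known reaction types are the intermolecular Michael additions of ene-amine tautomers of 2-alkyl-3H-indoles and of metalated ketimines to nitroalkenes, and the new elements are the intramolecular, group-selective course and the tertiary nucleophilic carbon. The cyclohexane closes in a 6-(enolendo)-exo-trig mode (the C=C of the aza-enolate inside the new ring, the nitronate carbon outside) and completes the 2-oxa-4-azabicyclo[3.3.1]nonan-3-one. The aminated carbon becomes a stereocentre by choice between its two arms: a bridge can only form to the arm that is cis to C2 across the oxazinanone ring (both must be axial), so the (S) spiro carbon fixes it by geometry and not by a conformational preference. The ring-fusion carbon is set in a chair-like transition state with the =CH–NO2 terminus equatorial and its hydrogen axial, anti to the carbamate nitrogen, since the axial alternative pushes the nitro group under the ring against the bridging CH2; the addition should be reversible under these conditions, and the equatorial nitromethyl isomer is also expected to be the more stable one. The step needs C- and not N-attack of the ambident anion (N-attack would give a strained bridged ene-amine and can revert), and it needs the nitroalkenes to outlast the base, which their neopentyl β-carbons, the lack of γ-hydrogens and the low temperature should secure. Anionic conditions are chosen over heat or acid because the neutral ene-amine could expel the C3 carbamate oxygen and aromatise to an indole.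

Step 13
Reactants: 17 bridged tetracyclic carbamate with nitromethyl and nitrovinyl groups
Product: 19 bridged tetracyclic carbamate with a formyl group on the aminated carbon (S) and the nitromethyl group on the ring-fusion carbon (S), via secondary ozonide 18 (not isolated)
Conditions: O3, CH2Cl2, −78 °C; then Me2S, −78 °C → rt
Reagents that add atoms: ozone, [O-][O+]=O
Why: Ozonolysis; cycloaddition of ozone to the remaining C=C bond and reductive cleavage of the ozonide give the aldehyde. The nitromethyl group is not ionised in neutral CH2Cl2 and is inert, the C=N bond and the benzo ring react more slowly than the alkene, and the aldehyde has no α-hydrogen, so the aminated stereocentre is safe.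

Step 14
Reactants: 20 pyrrolidine
Product: 21 3,4-dihydro-2H-pyrrole (1-pyrroline)
Conditions: Na2S2O8, AgNO3 (0.5 mol %), NaOH, H2O, 0 °C
Reagents that add atoms: none
Why: Silver-catalysed persulfate dehydrogenation of the secondary amine to the cyclic imine, a standard preparation of 1-pyrroline.

Step 15
Reactants: 19 formyl nitromethyl tetracycle; 21 1-pyrroline
Product: 23 nitro-substituted hexacyclic carbinolamine (24 bearing an equatorial nitro group on the ring CH2 between the ring-fusion and pyrrolidine carbons), via nitro-Mannich amino aldehyde 22 (not isolated)
Conditions: 21 (2 equiv), Et3N (0.2 equiv), THF, rt → 40 °C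
Reagents that add atoms: none
Why: Nitro-Mannich (aza-Henry) addition of the nitronate to the cyclic imine, after which the new secondary amine closes onto the neighbouring aldehyde to the six-membered carbinolamine, the known cascade of γ-nitro aldehydes with imines. C–C and C–N bond formation are both reversible, so the all-chair isomer (trans ring fusion, equatorial pyrrolidine carbon and nitro group, axial hydroxyl anti to the amine lone pair) should accumulate, and this is the configuration of 24 at the pyrrolidine and carbinolamine carbons.

Step 16
Reactants: 23 nitro-substituted hexacyclic carbinolamine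
Product: 24 Penicimutamide B
Conditions: Bu3SnH (5 equiv), AIBN (0.4 equiv in portions), toluene, 110 °C
Reagents that add atoms: none
Why: Radical denitration; the stannyl radical adds to a nitro oxygen, the C–N bond fragments to a secondary alkyl radical and hydrogen transfer from Bu3SnH completes the reduction. The radical carbon is not a stereocentre of 24, and the carbinolamine cannot dehydrate because its carbon neighbour is quaternary.

## Compound list

1 | 2-iodoaniline | Nc1ccccc1I | starting material
2 | 3-methylbut-1-yne | CC(C)C#C | starting material
3 | 2-(3-methylbut-1-yn-1-yl)aniline | CC(C)C#Cc1ccccc1N | intermediate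
4 | 2-(propan-2-yl)-1H-indole | CC(C)c1cc2ccccc2[nH]1 | intermediate
5 | N,N-dimethyl-1-[2-(propan-2-yl)-1H-indol-3-yl]methanamine | CC(C)c1[nH]c2ccccc2c1CN(C)C | intermediate
6 | diethyl 2-[(tert-butoxycarbonyl)amino]malonate | CCOC(=O)C(NC(=O)OC(C)(C)C)C(=O)OCC | starting material
7 | diethyl 2-[(tert-butoxycarbonyl)amino]-2-{[2-(propan-2-yl)-1H-indol-3-yl]methyl}malonate | CCOC(=O)C(Cc1c(C(C)C)[nH]c2ccccc12)(NC(=O)OC(C)(C)C)C(=O)OCC | intermediate
8 | tert-butyl N-(1,3-dihydroxy-2-{[2-(propan-2-yl)-1H-indol-3-yl]methyl}propan-2-yl)carbamate | CC(C)c1[nH]c2ccccc2c1CC(CO)(CO)NC(=O)OC(C)(C)C | intermediate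
9 | tert-butyl N-(2,2-dimethyl-5-{[2-(propan-2-yl)-1H-indol-3-yl]methyl}-1,3-dioxan-5-yl)carbamate | CC(C)c1[nH]c2ccccc2c1CC1(NC(=O)OC(C)(C)C)COC(C)(C)OC1 | intermediate
10 | tert-butyl N-(5-{[(3S)-3-hydroxy-2-(propan-2-yl)-3H-indol-3-yl]methyl}-2,2-dimethyl-1,3-dioxan-5-yl)carbamate | CC(C)C1=Nc2ccccc2[C@@]1(O)CC1(NC(=O)OC(C)(C)C)COC(C)(C)OC1 | intermediate
11 | dispiro carbamate: (3S)-2-(propan-2-yl)-3H-indole spiro at C3 to C6 of a 1,3-oxazinan-2-one, whose C4 is spiro to C5 of a 2,2-dimethyl-1,3-dioxane | CC(C)C1=Nc2ccccc2[C@@]12CC3(COC(C)(C)OC3)NC(=O)O2 | intermediate
12 | (3S)-4',4'-bis(hydroxymethyl)-2-(propan-2-yl)spiro[indole-3,6'-[1,3]oxazinan]-2'-one | CC(C)C1=Nc2ccccc2[C@@]12CC(CO)(CO)NC(=O)O2 | intermediate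
13 | (3S)-2'-oxo-2-(propan-2-yl)spiro[indole-3,6'-[1,3]oxazinane]-4',4'-dicarbaldehyde | CC(C)C1=Nc2ccccc2[C@@]12CC(C=O)(C=O)NC(=O)O2 | intermediate
14 | nitromethane | C[N+](=O)[O-] | starting material
15 | (3S)-4',4'-bis(1-hydroxy-2-nitroethyl)-2-(propan-2-yl)spiro[indole-3,6'-[1,3]oxazinan]-2'-one, mixture of carbinol diastereomers, not isolated | CC(C)C1=Nc2ccccc2[C@@]12CC(C(O)C[N+](=O)[O-])(C(O)C[N+](=O)[O-])NC(=O)O2 | intermediate
16 | (3S)-4',4'-bis[(E)-2-nitroethenyl]-2-(propan-2-yl)spiro[indole-3,6'-[1,3]oxazinan]-2'-one (key-step precursor) | CC(C)C1=Nc2ccccc2[C@@]12CC(NC(=O)O2)(/C=C/[N+](=O)[O-])/C=C/[N+](=O)[O-] | intermediate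
17 | bridged tetracyclic carbamate with an (E)-2-nitroethenyl group on the aminated carbon (S) and an equatorial nitromethyl group on the ring-fusion carbon (S); spiro carbon (S) (key-step product) | CC1(C)C2=Nc3ccccc3[C@@]23C[C@](/C=C/[N+](=O)[O-])(NC(=O)O3)[C@@H]1C[N+](=O)[O-] | intermediate
18 | secondary ozonide of 17 (5-nitro-1,2,4-trioxolan-3-yl group on the aminated carbon; trioxolane carbons unassigned), not isolated | CC1(C)C2=Nc3ccccc3[C@@]23C[C@](C4OOC(O4)[N+](=O)[O-])(NC(=O)O3)[C@@H]1C[N+](=O)[O-] | intermediate
19 | bridged tetracyclic carbamate with a formyl group on the aminated carbon (S) and a nitromethyl group on the ring-fusion carbon (S) | CC1(C)C2=Nc3ccccc3[C@@]23C[C@](C=O)(NC(=O)O3)[C@@H]1C[N+](=O)[O-] | intermediate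
20 | pyrrolidine | C1CCNC1 | starting material
21 | 3,4-dihydro-2H-pyrrole (1-pyrroline; handled as its trimer) | C1CC=NC1 | intermediate
22 | nitro-Mannich adduct of 19 and 21: formyl tetracycle whose ring-fusion carbon carries a nitro(pyrrolidin-2-yl)methyl group; pyrrolidine carbon (R), nitro carbon drawn as expected after equilibration; not isolated | CC1(C)C2=Nc3ccccc3[C@@]23C[C@](C=O)(NC(=O)O3)[C@@H]1[C@H]([N+](=O)[O-])[C@H]1CCCN1 | intermediate
23 | nitro-substituted hexacyclic carbinolamine: 24 with an equatorial nitro group on the ring CH2 between the ring-fusion and pyrrolidine carbons | CC1(C)C2=Nc3ccccc3[C@@]23C[C@]2(NC(=O)O3)[C@@H]1[C@H]([N+](=O)[O-])[C@H]1CCCN1[C@@H]2O | intermediate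
24 | Penicimutamide B | CC1(C)C2=Nc3ccccc3[C@@]23C[C@]2(NC(=O)O3)[C@@H]1C[C@H]1CCCN1[C@@H]2O | target

## Step count and least certain steps

Total: 16 steps. Longest linear sequence: 15 steps (steps 1–13, 15 and 16); step 14 is a one-step side branch.

**Step 12 (key step, proposed new method).**
- *What may go wrong:* base-induced oligomerisation of the nitroalkenes before the weakly acidic tertiary C–H is removed; loss of the C3 carbamate oxygen through the ene-amine with aromatisation to an indole; closure through the transition state with the nitrovinyl terminus axial. All three follow from the same fact: the carbon acid is weak and hindered, while the electrophile and the C3–O bond are sensitive.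
- *Fallback (known chemistry), from 16 back to 17:* the imine is temporarily unmasked as a ketone, whose mild-base intramolecular Michael addition to nitroalkenes is established. N-Acylation of the 3H-indole with 2-(trimethylsilyl)ethyl chloroformate (CH2Cl2/aq. NaHCO3) and mild acid hydrolysis of the resulting ene-carbamate should give the ring-opened keto carbamate F1. Alkoxide base (catalytic KOtBu, t-BuOH/THF) should then close the cyclohexanone by enolate Michael addition to the nitrovinyl arm cis to the acyl group, giving the bridged cyclohexanone F2 with the same arm selection and chair preference. TFA in CH2Cl2 removes the silylethyl carbamate, and the freed aniline condenses with the 2,2-dimethyl ketone to re-form the 3H-indole, which is 17.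

**Step 11.**
- *What may go wrong:* retro-aldol fragmentation of the β-nitro alkoxide or deformylation of the quaternary malondialdehyde under the basic Henry conditions, and incomplete second addition at the hindered aldehyde.
- *Fallback, from 13 back to 16:* Wittig methylenation of both aldehydes (Ph3P=CH2, THF, −78 → 0 °C) gives the divinyl carbamate F3, which passes through no β-nitro alkoxide. Radical nitration of both terminal alkenes (AgNO2, TEMPO, 4 Å molecular sieves, 1,2-dichloroethane, 70 °C) installs the (E)-nitro groups and gives 16.

**Step 15.**
- *What may go wrong:* slow addition of the neopentyl-type nitronate to 1-pyrroline, so that imine self-condensation takes over, and incomplete equilibration leaving the wrong configuration at the pyrrolidine carbon.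
- *Fallback, from 19 back to 23:* Henry addition of the nitromethyl group of 19 to commercial tert-butyl N-(4-oxobutyl)carbamate (tetramethylguanidine cat.) gives nitro alcohol F4. Mesylation and elimination give nitroalkene F5. TFA removes the Boc group; on neutralisation the primary amine closes the pyrrolidine by 5-exo-trig aza-Michael addition, and the resulting secondary amine closes the carbinolamine onto the aldehyde, which gives 23.

**Step 7.**
- *What may go wrong:* insufficient or wrong-sense facial selectivity with this 2-isopropyl substrate, and acid-promoted 1,2-shift of the product during the oxidation.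
- *Fallback, from 9 back to 11:* oxidation with dimethyldioxirane (acetone, −78 °C) gives the racemic carbinol F6. NaH closure as in step 8 gives the racemic dispiro carbamate F7, which has a single stereocentre and is resolved by preparative chromatography on a chiral stationary phase to give 11.

**Step 13.**
- *What may go wrong:* competing attack of ozone on the benzo ring or the C=N bond because the nitroalkene is electron-poor, and over-oxidation of the aldehyde.
- *Fallback, from 17 back to 19:* hydrolytic cleavage without an oxidant. Aqueous base (NaHCO3 or Et3N, THF/H2O) adds water to the nitroalkene to give nitro alcohol F8, which undergoes retro-Henry cleavage, the reverse of the reaction that built the arm. Co-evaporation of the nitromethane drives it to 19.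

## Further compounds

F1 | step 12 | 2-(trimethylsilyl)ethyl N-{2-[(6S)-6-(2-methylpropanoyl)-4,4-bis[(E)-2-nitroethenyl]-2-oxo-1,3-oxazinan-6-yl]phenyl}carbamate | CC(C)C(=O)[C@@]1(c2ccccc2NC(=O)OCC[Si](C)(C)C)CC(NC(=O)O1)(/C=C/[N+](=O)[O-])/C=C/[N+](=O)[O-]
F2 | step 12 | bridged 2,2-dimethylcyclohexanone analogue of 17 with a 2-{[2-(trimethylsilyl)ethoxy]carbonylamino}phenyl group on the carbinol carbon | CC1(C)C(=O)[C@@]2(c3ccccc3NC(=O)OCC[Si](C)(C)C)C[C@](/C=C/[N+](=O)[O-])(NC(=O)O2)[C@@H]1C[N+](=O)[O-]
F3 | step 11 | (3S)-4',4'-diethenyl-2-(propan-2-yl)spiro[indole-3,6'-[1,3]oxazinan]-2'-one | CC(C)C1=Nc2ccccc2[C@@]12CC(C=C)(C=C)NC(=O)O2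
F4 | step 15 | nitro alcohol from 19 and tert-butyl N-(4-oxobutyl)carbamate (carbinol and nitro carbons unassigned) | CC1(C)C2=Nc3ccccc3[C@@]23C[C@](C=O)(NC(=O)O3)[C@@H]1C([N+](=O)[O-])C(O)CCCNC(=O)OC(C)(C)C
F5 | step 15 | nitroalkene from dehydration of F4 (alkene geometry unassigned) | CC1(C)C2=Nc3ccccc3[C@@]23C[C@](C=O)(NC(=O)O3)[C@@H]1C([N+](=O)[O-])=CCCCNC(=O)OC(C)(C)C
F6 | step 7 | racemic tert-butyl N-(5-{[3-hydroxy-2-(propan-2-yl)-3H-indol-3-yl]methyl}-2,2-dimethyl-1,3-dioxan-5-yl)carbamate | CC(C)C1=Nc2ccccc2C1(O)CC1(NC(=O)OC(C)(C)C)COC(C)(C)OC1
F7 | step 7 | racemic dispiro carbamate (11 and its mirror image) | CC(C)C1=Nc2ccccc2C12CC3(COC(C)(C)OC3)NC(=O)O2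
F8 | step 13 | hydrate of 17: 1-hydroxy-2-nitroethyl group on the aminated carbon (carbinol carbon unassigned) | CC1(C)C2=Nc3ccccc3[C@@]23C[C@](C(O)C[N+](=O)[O-])(NC(=O)O3)[C@@H]1C[N+](=O)[O-]
A1 | alternative 1 | Z-dehydrotryptophan amide of (R)-2-prenylpyrrolidine with a Boc-amino group on the alkene | CC(C)=CC[C@H]1CCCN1C(=O)/C(NC(=O)OC(C)(C)C)=C/c1c[nH]c2ccccc12
A2 | alternative 1 | pentacyclic indole lactam with a Boc-amino group on the quaternary carbon | CC1(C)c2[nH]c3ccccc3c2C[C@]2(NC(=O)OC(C)(C)C)[C@@H]1C[C@H]1CCCN1C2=O
A3 | alternative 2 | N-benzyl nitrone of the α-keto ester tethered to the α-(2-nitrophenyl) enone (nitrone geometry unassigned) | C=C(c1ccccc1[N+](=O)[O-])C(=O)C(C)(C)[C@@H](C[C@H]1CCCN1C(=O)OC(C)(C)C)C(C(=O)OC)=[N+]([O-])Cc1ccccc1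
A4 | alternative 2 | bridged isoxazolidine on the 2,2-dimethylcyclohexanone | CC1(C)C(=O)[C@@]2(c3ccccc3[N+](=O)[O-])C[C@](C(=O)OC)(N(Cc3ccccc3)O2)[C@@H]1C[C@H]1CCCN1C(=O)OC(C)(C)C
A5 | alternative 3 | bicyclic lactam with the CMe2 aldehyde and the 2-nitrophenyl ketone side chain | O=CC(C)(C)[C@H]1C[C@H]2CCCN2C(=O)[C@@]1(CC(=O)c1ccccc1[N+](=O)[O-])NC(=O)OC(C)(C)C
A6 | alternative 3 | tricyclic α-hydroxy ketone with the 2-nitrophenyl carbinol | CC1(C)C(=O)[C@@](O)(c2ccccc2[N+](=O)[O-])C[C@]2(NC(=O)OC(C)(C)C)[C@@H]1C[C@H]1CCCN1C2=O
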